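**Retrosynthetic overview**

1. The cyclohexene is cut by a retro-Diels–Alder reaction into trans-communic acid (diene C12=C13–C14=C15) and ring-trans β-caryophyllen-14-oic acid (dienophile C4′=C5′); this union is the last step.
2. Ring A of the labdane (C1–C5, C10) is cut at C3–C4 and C5–C10. This gives a C4=C5 (Z)-methacrylate carrying the C19 ester and a C10=C1–C2=C3 diene; ring-B carbons C6–C9 are the tether, so one intramolecular [4+2] closes rings A and B.
3. The enabling feature is that C4 is the only substituted carbon of ring A besides the ring-fusion atoms, while C1 is a plain CH2. C1 can therefore carry a temporary ketone that makes the diene a 2-silyloxy diene. C8, the future exo-methylene carbon, carries an oxygen tied to C12 as a trans γ-lactone, which fixes C9 and the diene face.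
4. After cyclisation the C1 oxygen is removed, the lactone is opened to the 8-ketone and 12-aldehyde, and the C12–C16 diene and C8=CH2 are built by olefination.
5. Ring order: temporary γ-lactone, then rings A and B together, then the cyclohexene; the nine- and four-membered rings come from (−)-β-caryophyllene, whose C4′ methyl is oxidised with inversion and re-inversion of the ring alkene.

Key step: step 8

Remark on numbering: labdane numbering (C1–C20) is used for the diterpene half and primed caryophyllane numbering for the sesquiterpene half (C4′=C5′ ring alkene, C14′ the carbon on C4′).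
Assumption 1: the ProPhenol antipode in step 4 is the one that gives the (R)-carbinol; (S,S) is written.
Assumption 2: the SeO2 oxidation in step 15 is taken to relax the nine-membered ring to the cis-alkene, which steps 16 and 17 turn back into the trans-alkene.

**Route**

Step 1
Reactants: 1 methyl bis(2,2,2-trifluoroethyl)phosphonoacetate
Product: 2 methyl 2-[bis(2,2,2-trifluoroethoxy)phosphoryl]propanoate (racemic)
Conditions: KOtBu, MeI, THF, 0 °C → rt
Reagents that add atoms: iodomethane, CI
Why: SN2 C-methylation of the stabilised phosphonate anion should give the α-methyl olefination reagent; its stereocentre is racemic and is destroyed in step 2.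

Step 2
Reactants: 3 pent-4-enal; 2 methyl 2-[bis(2,2,2-trifluoroethoxy)phosphoryl]propanoate
Product: 4 methyl (2Z)-2-methylhepta-2,6-dienoate
Conditions: KN(SiMe3)2, 18-crown-6, THF, −78 °C
Reagents that add atoms: none
Why: In this Still–Gennari olefination the electron-poor phosphonate eliminates fast from the kinetic adduct under dissociating conditions, so the (Z)-2-methyl enoate (ester cis to the chain) should form selectively.

Step 3
Reactants: 4 methyl (2Z)-2-methylhepta-2,6-dienoate
Product: 5 methyl (2Z)-2-methyl-6-oxohex-2-enoate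
Conditions: OsO4 (cat.), NaIO4, 2,6-lutidine, dioxane/H2O, rt
Reagents that add atoms: osmium tetroxide, O=[Os](=O)(=O)=O; sodium periodate, [Na+].[O-]I(=O)(=O)=O
Why: In this Lemieux–Johnson cleavage OsO4 should dihydroxylate the electron-rich terminal alkene much faster than the electron-poor trisubstituted enoate, and periodate cleaves the diol to the aldehyde; no stereocentre is formed.

Step 4
Reactants: 5 methyl (2Z)-2-methyl-6-oxohex-2-enoate; 6 methyl propiolate
Product: 7 dimethyl (2Z,6R)-6-hydroxy-2-methylnon-2-en-7-ynedioate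
Conditions: Me2Zn, (S,S)-ProPhenol (20 mol %), Ph3P=O (40 mol %), toluene, 0 → 4 °C
Reagents that add atoms: none
Why: Catalytic enantioselective alkynylation of the aldehyde by the zinc acetylide of methyl propiolate on the dinuclear zinc–ProPhenol catalyst should set the (R)-carbinol at C8, the stereocentre that relays to all others of the labdane half.

Step 5
Reactants: 7 dimethyl (2Z,6R)-6-hydroxy-2-methylnon-2-en-7-ynedioate
Product: 9 methyl (2Z)-2-methyl-5-[(2R)-5-oxo-2,5-dihydrofuran-2-yl]pent-2-enoate, via Z-hydroxy diester 8 (not isolated)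
Conditions: H2 (1 atm), Pd/CaCO3–Pb(OAc)2 (Lindlar catalyst), quinoline, EtOAc, rt; then pyridinium p-toluenesulfonate (cat.), CH2Cl2, rt
Reagents that add atoms: none
Why: Lindlar semihydrogenation gives the (Z)-4-hydroxy enoate, which lactonises to the butenolide; the trisubstituted enoate is not reduced and C8 is untouched.

Step 6
Reactants: 9 methyl (2Z)-2-methyl-5-[(2R)-5-oxo-2,5-dihydrofuran-2-yl]pent-2-enoate; 10 S-ethyl propanethioate
Product: 11 S-ethyl 2-{(2R,3R)-2-[(3Z)-5-methoxy-4-methyl-5-oxopent-3-en-1-yl]-5-oxooxolan-3-yl}propanethioate (both epimers at the carbon next to the thioester)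
Conditions: 10, LiN(iPr)2, THF, −78 °C; then 9, −78 °C; AcOH quench
Reagents that add atoms: none
Why: Michael addition of the lithium thioester enolate should occur only at the butenolide (the α-methyl enoate is a far poorer acceptor) and anti to the C8 side chain, which sets C9 as the trans-lactone; the epimeric carbon (C10) becomes sp2 in step 8.

Step 7
Reactants: 11 S-ethyl 2-{(2R,3R)-2-[(3Z)-5-methoxy-4-methyl-5-oxopent-3-en-1-yl]-5-oxooxolan-3-yl}propanethioate
Product: 12 methyl (2Z)-2-methyl-5-[(2R,3R)-5-oxo-3-(3-oxopent-4-en-2-yl)oxolan-2-yl]pent-2-enoate (both epimers at the ketone α-carbon)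
Conditions: Bu3SnCH=CH2, Pd2(dba)3 (cat.), tri(2-furyl)phosphine, CuOP(O)Ph2, THF, rt → 50 °C
Reagents that add atoms: tributyl(vinyl)stannane, C=C[Sn](CCCC)(CCCC)CCCC
Why: In this Liebeskind–Srogl-type ketone synthesis zerovalent palladium inserts into the C–S bond, the cuprous phosphinate takes up the thiolate and mediates transfer of vinyl from tin, and the vinyl ketone forms under neutral conditions that leave lactone, enoate and C9 untouched.

Step 8
Reactants: 12 methyl (2Z)-2-methyl-5-[(2R,3R)-5-oxo-3-(3-oxopent-4-en-2-yl)oxolan-2-yl]pent-2-enoate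
Product: 15 methyl 8α,12-epoxy-1,12-dioxo-13,14,15,16,17-pentanorlabdan-19-oate (trans-decalin; 5α-H; 9α-H; 10β-CH3; 4β-CO2CH3; trans-fused γ-lactone), via silyl dienol ether 13 (not isolated), via silyl enol ether cycloadduct 14 (not isolated)
Conditions: TBSOTf, Et3N, CH2Cl2, −78 → 0 °C; then toluene (0.01 M), 110 °C, sealed tube; then 1 M HCl, THF, rt
Reagents that add atoms: none
Why: Soft enolisation at C10, the only enolisable side of the vinyl ketone, gives the cross-conjugated (Z)-2-silyloxy diene C3=C2–C1(OTBS)=C10, which adds to the tethered (Z)-methacrylate C4=C5 in a thermal, asynchronous intramolecular Diels–Alder reaction (a formal double Michael addition) that forms C5–C10 and C3–C4 together; the closest known reaction types are the intramolecular Diels–Alder reactions of undeca-2,8,10-trienoates and of 2-silyloxy dienes. Ring B closes across the four-atom tether C6–C9 in a chair-like fused (type 1) mode and ring A is the new cyclohexene of the same six-membered cycloaddition. C5 and C10 follow from the anti (trans-fused) chair transition state, in which the trans γ-lactone holds C8–O and C9–C11 diequatorial and so offers only one diene face, and C4 follows from the (Z)-dienophile reacting with its ester exo, which puts the ester cis to the angular methyl. The selectivity needed is the trans-fused exo-ester mode over the cis-fused endo mode; it should be secured by 1,3-allylic strain between the bulky silyloxy group on C1 and the substituents on C9, which is relieved only when H9 lies in the diene plane as in the trans-fused chair, and by the α-methyl of the dienophile, which cancels the endo preference of the ester and would meet the inside methyl on C10 in the endo mode. Both epimers of 12 give the same diene, so no stereocentre outside the lactone has to be set beforehand.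

Step 9
Reactants: 15 methyl 8α,12-epoxy-1,12-dioxo-13,14,15,16,17-pentanorlabdan-19-oate
Product: 16 methyl 1,1-(ethane-1,2-diyldisulfanediyl)-8α,12-epoxy-12-oxo-13,14,15,16,17-pentanorlabdan-19-oate (1,1-dithiolane of 15)
Conditions: HS(CH2)2SH, BF3·OEt2, CH2Cl2, 0 °C → rt
Reagents that add atoms: ethane-1,2-dithiol, SCCS
Why: Lewis-acid-promoted thioketalisation should take place only at the ketone, since lactone and hindered ester do not react; no stereocentre changes.

Step 10
Reactants: 16 methyl 1,1-(ethane-1,2-diyldisulfanediyl)-8α,12-epoxy-12-oxo-13,14,15,16,17-pentanorlabdan-19-oate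
Product: 17 methyl 8α,12-epoxy-12-oxo-13,14,15,16,17-pentanorlabdan-19-oate
Conditions: Raney Ni, EtOH, reflux
Reagents that add atoms: none
Why: Raney Ni hydrogenolysis of both C–S bonds (Mozingo reduction) turns C1 into a methylene and so removes the temporary oxygen; no alkene is present and no stereocentre is touched.

Step 11
Reactants: 17 methyl 8α,12-epoxy-12-oxo-13,14,15,16,17-pentanorlabdan-19-oate
Product: 18 methyl 8α,12-dihydroxy-13,14,15,16,17-pentanorlabdan-19-oate
Conditions: LiBH4, THF, 0 °C → rt
Reagents that add atoms: none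
Why: Chemoselective hydride reduction should open the γ-lactone to the 8,12-diol and leave the axial, neopentyl-type C19 methyl ester; C8 and C9 keep their configuration.

Step 12
Reactants: 18 methyl 8α,12-dihydroxy-13,14,15,16,17-pentanorlabdan-19-oate
Product: 20 methyl (12E)-8,14-dioxo-15,17-dinorlabd-12-en-19-oate, via keto aldehyde 19 (not isolated)
Conditions: (COCl)2, DMSO, CH2Cl2, −78 °C; Et3N, −78 → −20 °C; work-up; then Ph3P=C(CH3)CHO, toluene, 80 °C
Reagents that add atoms: 2-(triphenylphosphoranylidene)propanal, CC(C=O)=P(c1ccccc1)(c1ccccc1)c1ccccc1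
Why: Swern oxidation activates both hydroxyls before base is added, so the 1,4-diol should go to the keto aldehyde without lactol formation, and the stabilised ylide then olefinates only the aldehyde (Wittig reaction) to the (E)-2-methyl enal; C9, now α to the ketone, is kept cold while amine is present.

Step 13
Reactants: 20 methyl (12E)-8,14-dioxo-15,17-dinorlabd-12-en-19-oate
Product: 21 methyl trans-communate (methyl labda-8(17),12E,14-trien-19-oate)
Conditions: Zn, CH2Br2, TiCl4, THF, 0 °C (reagent aged); then 20, CH2Cl2, rt
Reagents that add atoms: dibromomethane, BrCBr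
Why: Takai–Lombardo methylenation converts both the enal carbonyl and the hindered C8 ketone into methylene groups with a non-basic zinc–titanium reagent, which should spare the enolisable C9 centre, the ester and the (12E)-alkene.

Step 14
Reactants: 21 methyl trans-communate
Product: 22 trans-communic acid (labda-8(17),12E,14-trien-19-oic acid)
Conditions: NaSPr, DMF, 90 °C; then 1 M HCl
Reagents that add atoms: none
Why: SN2 dealkylation by thiolate at the methyl carbon should cleave the axial ester that is too hindered for saponification; nothing else in the triene is electrophilic.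

Step 15
Reactants: 23 (−)-β-caryophyllene
Product: 24 14-hydroxyisocaryophyllene (ring-cis C4′=C5′; 4′E by the sequence rule)
Conditions: SeO2 (0.5 equiv), t-BuOOH, CH2Cl2, 0 °C → rt
Reagents that add atoms: selenium dioxide, O=[Se]=O; tert-butyl hydroperoxide, CC(C)(C)OO
Why: In this SeO2 allylic oxidation (ene reaction, then 2,3-sigmatropic shift) only the C4′ methyl has C–H bonds aligned with the strained ring π-bond, and the sigmatropic step is expected to relax the ring to the cis-alkene, as is known for E-configured methyl-bearing alkenes of ten-membered germacranolides; C1′ and C9′ are untouched.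

Step 16
Reactants: 24 14-hydroxyisocaryophyllene
Product: 25 cis-4′,5′-epoxide of 24 (C3′ and C6′ cis on the oxirane; one diastereomer drawn)
Conditions: VO(acac)2 (cat.), t-BuOOH, CH2Cl2, 0 °C
Reagents that add atoms: tert-butyl hydroperoxide, CC(C)(C)OO
Why: Vanadium-catalysed hydroxyl-directed epoxidation should oxidise the allylic-alcohol alkene and leave the isolated exocyclic methylene; either face may react because both cis-epoxide diastereomers converge in step 17.

Step 17
Reactants: 25 cis-4′,5′-epoxide of 24
Product: 26 14-hydroxy-β-caryophyllene (ring-trans C4′=C5′; 4′Z by the sequence rule)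
Conditions: KPPh2, THF, 0 °C → rt; then MeI, rt
Reagents that add atoms: none
Why: Phosphide opens the epoxide at C5′ with inversion, and P-methylation followed by syn elimination of the betaine (alkene inversion through a β-hydroxyphosphonium salt) should turn the cis-epoxide stereospecifically into the trans ring alkene.

Step 18
Reactants: 26 14-hydroxy-β-caryophyllene
Product: 28 β-caryophyllen-14-oic acid ((1R,4Z,9S)-11,11-dimethyl-8-methylidenebicyclo[7.2.0]undec-4-ene-4-carboxylic acid; ring-trans), via enal 27 (not isolated)
Conditions: MnO2, CH2Cl2, rt; filter; then NaClO2, NaH2PO4, 2-methylbut-2-ene, t-BuOH/H2O, 0 °C → rt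
Reagents that add atoms: sodium chlorite, [Na+].[O-]Cl=O
Why: MnO2 oxidises the allylic alcohol to the enal and Pinnick oxidation with a hypochlorite scavenger should take it to the acid without touching the alkenes or the ring geometry.

Step 19
Reactants: 22 trans-communic acid; 28 β-caryophyllen-14-oic acid
Product: 29 target diacid CNP0330729.1
Conditions: toluene (1 M), BHT (cat.), 110 °C, sealed tube
Reagents that add atoms: none
Why: In this thermal intermolecular Diels–Alder reaction the more advanced bond should form between the unsubstituted diene terminus C15 and C5′ (ortho regiochemistry, C12 to C4′), the carboxyl is endo (cis to the C11 methylene on C12), the ring-trans dienophile gives the trans ring fusion, and the diene adds to the exposed outer face of the nine-membered ring, the face attacked in epoxidation of β-caryophyllene.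

**Compound list**

1 | methyl bis(2,2,2-trifluoroethyl)phosphonoacetate | COC(=O)CP(=O)(OCC(F)(F)F)OCC(F)(F)F | starting material
2 | methyl 2-[bis(2,2,2-trifluoroethoxy)phosphoryl]propanoate (racemic) | COC(=O)C(C)P(=O)(OCC(F)(F)F)OCC(F)(F)F | intermediate
3 | pent-4-enal | C=CCCC=O | starting material
4 | methyl (2Z)-2-methylhepta-2,6-dienoate | COC(=O)/C(C)=C\CCC=C | intermediate
5 | methyl (2Z)-2-methyl-6-oxohex-2-enoate | COC(=O)/C(C)=C\CCC=O | intermediate
6 | methyl propiolate | C#CC(=O)OC | starting material
7 | dimethyl (2Z,6R)-6-hydroxy-2-methylnon-2-en-7-ynedioate | COC(=O)/C(C)=C\CC[C@@H](O)C#CC(=O)OC | intermediate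
8 | dimethyl (2Z,6R,7Z)-6-hydroxy-2-methylnona-2,7-dienedioate | COC(=O)/C(C)=C\CC[C@@H](O)/C=C\C(=O)OC | intermediate
9 | methyl (2Z)-2-methyl-5-[(2R)-5-oxo-2,5-dihydrofuran-2-yl]pent-2-enoate | COC(=O)/C(C)=C\CC[C@H]1OC(=O)C=C1 | intermediate
10 | S-ethyl propanethioate | CCSC(=O)CC | starting material
11 | S-ethyl 2-{(2R,3R)-2-[(3Z)-5-methoxy-4-methyl-5-oxopent-3-en-1-yl]-5-oxooxolan-3-yl}propanethioate (epimers at the thioester α-carbon) | COC(=O)/C(C)=C\CC[C@H]1OC(=O)C[C@@H]1C(C)C(=O)SCC | intermediate
12 | methyl (2Z)-2-methyl-5-[(2R,3R)-5-oxo-3-(3-oxopent-4-en-2-yl)oxolan-2-yl]pent-2-enoate (epimers at the ketone α-carbon) | COC(=O)/C(C)=C\CC[C@H]1OC(=O)C[C@@H]1C(C)C(=O)C=C | intermediate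
13 | methyl (2Z)-5-[(2R,3R)-3-{(2Z)-3-[(tert-butyldimethylsilyl)oxy]penta-2,4-dien-2-yl}-5-oxooxolan-2-yl]-2-methylpent-2-enoate | COC(=O)/C(C)=C\CC[C@H]1OC(=O)C[C@@H]1/C(C)=C(O[Si](C)(C)C(C)(C)C)/C=C | intermediate
14 | methyl 1-[(tert-butyldimethylsilyl)oxy]-8α,12-epoxy-12-oxo-13,14,15,16,17-pentanorlabd-1-en-19-oate | O=C1C[C@@H]2[C@@]3(C)C(O[Si](C)(C)C(C)(C)C)=CC[C@](C)(C(=O)OC)[C@@H]3CC[C@H]2O1 | intermediate
15 | methyl 8α,12-epoxy-1,12-dioxo-13,14,15,16,17-pentanorlabdan-19-oate | O=C1C[C@@H]2[C@@]3(C)C(=O)CC[C@](C)(C(=O)OC)[C@@H]3CC[C@H]2O1 | intermediate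
16 | 1,1-dithiolane of 15 | O=C1C[C@@H]2[C@@]3(C)C4(SCCS4)CC[C@](C)(C(=O)OC)[C@@H]3CC[C@H]2O1 | intermediate
17 | methyl 8α,12-epoxy-12-oxo-13,14,15,16,17-pentanorlabdan-19-oate | O=C1C[C@@H]2[C@@]3(C)CCC[C@](C)(C(=O)OC)[C@@H]3CC[C@H]2O1 | intermediate
18 | methyl 8α,12-dihydroxy-13,14,15,16,17-pentanorlabdan-19-oate | OCC[C@H]1[C@H](O)CC[C@@H]2[C@]1(C)CCC[C@]2(C)C(=O)OC | intermediate
19 | methyl 8,12-dioxo-13,14,15,16,17-pentanorlabdan-19-oate | O=CC[C@H]1C(=O)CC[C@@H]2[C@]1(C)CCC[C@]2(C)C(=O)OC | intermediate
20 | methyl (12E)-8,14-dioxo-15,17-dinorlabd-12-en-19-oate | O=C/C(C)=C/C[C@H]1C(=O)CC[C@@H]2[C@]1(C)CCC[C@]2(C)C(=O)OC | intermediate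
21 | methyl trans-communate | C=C/C(C)=C/C[C@H]1C(=C)CC[C@@H]2[C@]1(C)CCC[C@]2(C)C(=O)OC | intermediate
22 | trans-communic acid | C=C/C(C)=C/C[C@H]1C(=C)CC[C@@H]2[C@]1(C)CCC[C@]2(C)C(=O)O | intermediate
23 | (−)-β-caryophyllene, (1R,4E,9S)-4,11,11-trimethyl-8-methylidenebicyclo[7.2.0]undec-4-ene | C=C1CC/C=C(\C)CC[C@@H]2[C@@H]1CC2(C)C | starting material
24 | 14-hydroxyisocaryophyllene, [(1R,4E,9S)-11,11-dimethyl-8-methylidenebicyclo[7.2.0]undec-4-en-4-yl]methanol (ring-cis) | C=C1CC/C=C(/CO)CC[C@@H]2[C@@H]1CC2(C)C | intermediate
25 | cis-4′,5′-epoxide of 24 (one diastereomer drawn) | C=C1CC[C@H]2O[C@@]2(CO)CC[C@@H]2[C@@H]1CC2(C)C | intermediate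
26 | 14-hydroxy-β-caryophyllene, [(1R,4Z,9S)-11,11-dimethyl-8-methylidenebicyclo[7.2.0]undec-4-en-4-yl]methanol (ring-trans) | C=C1CC/C=C(\CO)CC[C@@H]2[C@@H]1CC2(C)C | intermediate
27 | β-caryophyllen-14-al (ring-trans) | C=C1CC/C=C(\C=O)CC[C@@H]2[C@@H]1CC2(C)C | intermediate
28 | β-caryophyllen-14-oic acid (ring-trans) | C=C1CC/C=C(\C(=O)O)CC[C@@H]2[C@@H]1CC2(C)C | intermediate
29 | target diacid: adduct of 22 (C12 and C15) with 28 (C4′ and C5′); 4′-carboxyl cis to the C11 methylene on C12; trans ring fusion | C=C1CC[C@H]2CC=C(C)[C@@H](C[C@H]3C(=C)CC[C@@H]4[C@]3(C)CCC[C@]4(C)C(=O)O)[C@]2(C(=O)O)CC[C@@H]2[C@@H]1CC2(C)C | target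

**Step count and risks**

Total step count: 19. Longest linear sequence: 15 steps (steps 1 to 14, then step 19).

Steps most likely to fail:

- **Step 8.** The cis-fused endo pathway may compete and erode fusion selectivity; part of the silyl dienol ether may sit in the geometry that cannot reach the dienophile; the vinyl ketone may oligomerise before cyclisation. The fallback changes the diene and the control element. It sets out from 9: conjugate addition of the cuprate of 1-ethoxyvinyllithium should give enol ether lactone F1, and mild acid gives trans acetyl lactone F2 (kept free of base). Ramirez dibromo-olefination (CBr4, P(OiPr)3) gives dibromoalkene F3, and Stille mono-vinylation at the bromine trans to the lactone carbon gives bromodiene F4, whose bromine on C1 is a removable steric directing group for the trans-fused mode. Thermal intramolecular Diels–Alder reaction (toluene, 160 °C) gives vinyl bromide F5, and H2, Pd/C, Et3N removes bromine and the C1=C2 bond. The fallback comes back to the route at 17, so steps 9 and 10 fall away.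

- **Step 19.** Reactivity may be too low at temperatures the strained trans ring alkene tolerates (geometric isomerisation), with erosion of regio-, endo- and facial selectivity. The fallback couples at the aldehyde oxidation level with Lewis acid activation. It sets out from 21 and from enal 27 (isolated after the MnO2 stage of step 18): Me2AlCl in CH2Cl2 at low temperature should give adduct aldehyde ester F6, Pinnick oxidation gives acid ester F7, and thiolate demethylation as in step 14 comes back to the route at 29.

- **Step 15.** Oxidation may occur at other allylic positions, the strained alkene may be epoxidised, or a mixture of ring geometries may form. The fallback stores the oxygen on the ring first. It sets out from 23: mCPBA should give caryophyllene oxide F8 (trans-epoxide), lithium diethylamide opens it to exocyclic allylic alcohol F9, hydroxyl-directed epoxidation (VO(acac)2, t-BuOOH) gives spiro-epoxy alcohol F10, and Payne rearrangement (aqueous NaOH, t-BuOH) with inversion at C4′ comes back to the route at 25.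

Further compounds
F1 | step 8 | enol ether lactone: methyl (2Z)-5-[trans-3-(1-ethoxyethenyl)-5-oxooxolan-2-yl]-2-methylpent-2-enoate (ring configuration as in 11) | COC(=O)/C(C)=C\CC[C@H]1OC(=O)C[C@@H]1C(=C)OCC
F2 | step 8 | acetyl lactone: methyl (2Z)-5-[trans-3-acetyl-5-oxooxolan-2-yl]-2-methylpent-2-enoate (ring configuration as in 11) | COC(=O)/C(C)=C\CC[C@H]1OC(=O)C[C@@H]1C(C)=O
F3 | step 8 | dibromoalkene: methyl (2Z)-5-[(2R,3R)-3-(1,1-dibromoprop-1-en-2-yl)-5-oxooxolan-2-yl]-2-methylpent-2-enoate | COC(=O)/C(C)=C\CC[C@H]1OC(=O)C[C@@H]1C(C)=C(Br)Br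
F4 | step 8 | bromodiene: methyl (2Z)-5-[(2R,3R)-3-[(2Z)-3-bromopenta-2,4-dien-2-yl]-5-oxooxolan-2-yl]-2-methylpent-2-enoate | COC(=O)/C(C)=C\CC[C@H]1OC(=O)C[C@@H]1/C(C)=C(Br)/C=C
F5 | step 8 | vinyl bromide: methyl 1-bromo-8α,12-epoxy-12-oxo-13,14,15,16,17-pentanorlabd-1-en-19-oate | O=C1C[C@@H]2[C@@]3(C)C(Br)=CC[C@](C)(C(=O)OC)[C@@H]3CC[C@H]2O1
F6 | step 19 | adduct aldehyde ester: 29 with CHO on C4′ and the C19 methyl ester | C=C1CC[C@H]2CC=C(C)[C@@H](C[C@H]3C(=C)CC[C@@H]4[C@]3(C)CCC[C@]4(C)C(=O)OC)[C@]2(C=O)CC[C@@H]2[C@@H]1CC2(C)C
F7 | step 19 | acid ester: 29 as its C19 methyl ester | C=C1CC[C@H]2CC=C(C)[C@@H](C[C@H]3C(=C)CC[C@@H]4[C@]3(C)CCC[C@]4(C)C(=O)OC)[C@]2(C(=O)O)CC[C@@H]2[C@@H]1CC2(C)C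
F8 | step 15 | caryophyllene oxide (trans-4′,5′-epoxide) | C=C1CC[C@H]2O[C@]2(C)CC[C@@H]2[C@@H]1CC2(C)C
F9 | step 15 | exocyclic allylic alcohol: caryophylla-4(12),8(13)-dien-5-ol | C=C1CC[C@@H](O)C(=C)CC[C@@H]2[C@@H]1CC2(C)C
F10 | step 15 | spiro-epoxy alcohol: 4′,12′-epoxide of F9 | C=C1CC[C@@H](O)[C@@]2(CO2)CC[C@@H]3[C@@H]1CC3(C)C
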